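**Retrosynthetic overview**
- The last disconnection is fluoride removal of the side-chain silyl ether. Before it, ring B is cut at C4–C4a and O1–C2 into a ring A resorcinol carrying the complete (2R,3R) side chain and a ring C enaminoester (a formylacetate equivalent with ring C on its α-carbon).
- The strategy rests on one feature: in that resorcinol C4a is the only ring A carbon still bearing hydrogen, ortho to the C8a hydroxyl and para to the C7 hydroxyl, so the C2–C3–C4 unit can be annulated in one orientation only.
- Resorcinol: the aryl–C1'' bond comes from SN2 opening of (2R,3R)-2,3-dimethyloxirane (made from the diol) by an aryl Grignard reagent; the C6 methyl from bromination and Suzuki methylation; then demethylation and silylation.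
- Enaminoester: Claisen acylation of acetoacetate dianion with silylated methyl (S)-3-hydroxybutanoate, acid cyclodehydration to ring C, then aminomethylenation.
- Ring order: ring A is bought, ring C closes in step 11, ring B closes last in step 13.

Key step: step 13

Remark: coumarin numbering (O1, C2–C4, C4a, C5–C8, C8a) is used for ring A and ring B atoms in all intermediates, ring C atoms are primed and side-chain atoms double-primed; it is assumed that the side-chain alcohol must be masked in the key step, because as a free hydroxyl it could add to C4 and close an isochroman.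

**Route**

Step 1
Reactants: 1 2,6-dimethoxytoluene
Product: 3 5-bromo-1,3-dimethoxy-2-methylbenzene, via aryl pinacolboronate 2 (not isolated)
Conditions: B2pin2 (1.0 equiv), [Ir(OMe)(cod)]2 (1.5 mol%), 4,4'-di-tert-butyl-2,2'-bipyridine (3 mol%), THF, 80 °C; evaporate; CuBr2 (3 equiv), MeOH/H2O 1:1, 80 °C
Reagents that add atoms: bis(pinacolato)diboron CC1(C)OB(OC1(C)C)B1OC(C)(C)C(C)(C)O1 (boron and pinacolate are carried only by intermediate 2); copper dibromide Br[Cu]Br
Why: Iridium-catalysed aromatic C–H borylation is sterically governed and should reach only the C–H para to the ring methyl (the one hydrogen with no ortho substituent), and copper-mediated bromodeboronation then swaps boron for bromine at that carbon.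

Step 2
Reactants: 4 (2R,3R)-butane-2,3-diol
Product: 5 (2R,3S)-3-bromobutan-2-yl acetate
Conditions: HBr (33% in AcOH), 0 °C → rt
Reagents that add atoms: acetic acid CC(=O)O; hydrogen bromide Br
Why: Diol-to-bromoacetate conversion through a cyclic acetoxonium (1,3-dioxolan-2-ylium) ion, which bromide opens by SN2, so that the brominated carbon is inverted (to S) while the acetoxy carbon keeps R.

Step 3
Reactants: 5 (2R,3S)-3-bromobutan-2-yl acetate
Product: 6 (2R,3R)-2,3-dimethyloxirane
Conditions: KOH (2.5 equiv), ethylene glycol/H2O, rt → 70 °C, product distilled out as it forms (bp 54 °C)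
Reagents that add atoms: none
Why: Base-mediated epoxide closure (intramolecular Williamson reaction): the acetate is cleaved and the alkoxide displaces bromide with a second inversion, returning that carbon to R and giving the trans (2R,3R) oxirane.

Step 4
Reactants: 3 5-bromo-1,3-dimethoxy-2-methylbenzene; 6 (2R,3R)-2,3-dimethyloxirane
Product: 8 (2R,3R)-3-(3,5-dimethoxy-4-methylphenyl)butan-2-ol, via arylmagnesium bromide 7 (not isolated)
Conditions: Mg, THF, 50 °C; then CuI (10 mol%), 6 (1.2 equiv), −30 → 0 °C; 1 M HCl, 0 °C
Reagents that add atoms: magnesium [Mg] (carried only by intermediate 7)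
Why: Copper-catalysed SN2 opening of an epoxide by an aryl Grignard reagent: the attacked carbon is inverted and becomes the (R)-configured benzylic centre C1'', the untouched carbinol carbon C2'' stays R, and the C2 symmetry of 6 makes both epoxide carbons equivalent so that a single product is expected.

Step 5
Reactants: 8 (2R,3R)-3-(3,5-dimethoxy-4-methylphenyl)butan-2-ol
Product: 9 (2R,3R)-3-(2-bromo-3,5-dimethoxy-4-methylphenyl)butan-2-ol
Conditions: NBS (1.0 equiv), MeCN, 0 °C
Reagents that add atoms: N-bromosuccinimide O=C1CCC(=O)N1Br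
Why: Electrophilic aromatic bromination; the two free ring positions are equivalent, each ortho to one methoxy and para to the other, so one equivalent of reagent should give a single monobromide.

Step 6
Reactants: 9 (2R,3R)-3-(2-bromo-3,5-dimethoxy-4-methylphenyl)butan-2-ol
Product: 10 (2R,3R)-3-(3,5-dimethoxy-2,4-dimethylphenyl)butan-2-ol
Conditions: MeB(OH)2 (3 equiv), Pd(OAc)2 (5 mol%), SPhos (10 mol%), K3PO4 (3 equiv), toluene/H2O 10:1, 100 °C
Reagents that add atoms: methylboronic acid CB(O)O
Why: Suzuki–Miyaura methylation with a bulky electron-rich biaryl phosphine suited to di-ortho-substituted, electron-rich aryl bromides; the free alcohol and both stereocentres take no part.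

Step 7
Reactants: 10 (2R,3R)-3-(3,5-dimethoxy-2,4-dimethylphenyl)butan-2-ol
Product: 11 5-[(2R,3R)-3-hydroxybutan-2-yl]-2,4-dimethylbenzene-1,3-diol
Conditions: BBr3 (5 equiv), CH2Cl2, −78 °C → rt; MeOH, then H2O, 0 °C
Reagents that add atoms: none
Why: Lewis-acid cleavage of aryl methyl ethers (bromide attack on the O-methyl groups of the aryloxyborane adducts); the side-chain hydroxyl is parked as a borate ester that water releases, and aryl participation at its carbon is weak because the ipso ring carbon lies meta to both oxygens.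

Step 8
Reactants: 11 5-[(2R,3R)-3-hydroxybutan-2-yl]-2,4-dimethylbenzene-1,3-diol
Product: 13 5-[(2R,3R)-3-(tert-butyldiphenylsilyloxy)butan-2-yl]-2,4-dimethylbenzene-1,3-diol, via bis-silyl ether 12 (not isolated)
Conditions: TBDPSCl (2.5 equiv), imidazole (5 equiv), DMF, 40 °C; then MeOH, K2CO3 (0.2 equiv), 0 °C → rt
Reagents that add atoms: tert-butyl(chloro)diphenylsilane CC(C)(C)[Si](Cl)(c1ccccc1)c1ccccc1
Why: O-Silylation followed by chemoselective methanolysis of the aryl silyl ether: the alcohol and the less hindered phenol (ortho to the free ring carbon) are silylated, the phenol flanked by two methyls is expected to resist the bulky chloride, and carbonate in methanol then cleaves only the Si–OAr bond because phenoxide is much the better leaving group.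

Step 9
Reactants: 14 methyl (S)-3-hydroxybutanoate
Product: 15 methyl (S)-3-(tert-butyldimethylsilyloxy)butanoate
Conditions: TBSCl (1.2 equiv), imidazole (2.5 equiv), DMF, rt
Reagents that add atoms: tert-butyl(chloro)dimethylsilane CC(C)(C)[Si](C)(C)Cl
Why: Imidazole-promoted O-silylation removes the hydroxyl proton that would quench the dianion of the next step and leaves the stereocentre untouched.

Step 10
Reactants: 16 methyl acetoacetate; 15 methyl (S)-3-(tert-butyldimethylsilyloxy)butanoate
Product: 18 methyl (S)-7-(tert-butyldimethylsilyloxy)-3,5-dioxooctanoate, via acetoacetate dianion 17 (not isolated)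
Conditions: 16 (2.2 equiv), NaH (2.3 equiv), THF, 0 °C; n-BuLi (2.2 equiv), 0 °C; then 15 (1.0 equiv), −78 → 0 °C; cold 1 M HCl
Reagents that add atoms: sodium hydride [Na+].[H-]; n-butyllithium [Li]CCCC (sodium and lithium are carried only by intermediate 17)
Why: Crossed Claisen acylation in which the terminal carbanion of the acetoacetate dianion adds to the ester carbonyl of 15, while the second equivalent of dianion deprotonates the diketoester as it forms so that it is not attacked again; the silyloxy-bearing carbon is not an acidic position.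

Step 11
Reactants: 18 methyl (S)-7-(tert-butyldimethylsilyloxy)-3,5-dioxooctanoate
Product: 20 methyl 2-[(2S)-2-methyl-4-oxo-3,4-dihydro-2H-pyran-6-yl]acetate, via hydroxy diketoester 19 (not isolated)
Conditions: TFA/CH2Cl2 1:4, H2O (2 equiv), 0 °C → rt
Reagents that add atoms: none
Why: Acidic desilylation frees the C7 hydroxyl, which adds to the C3 ketone and loses water to give the vinylogous ester of ring C (cyclodehydration of a δ-hydroxy-β-diketone, 6-exo-trig); the C7–O bond is never broken, so the (S) centre becomes C2' unchanged.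

Step 12
Reactants: 20 methyl 2-[(2S)-2-methyl-4-oxo-3,4-dihydro-2H-pyran-6-yl]acetate
Product: 21 methyl (E)-3-(dimethylamino)-2-[(2S)-2-methyl-4-oxo-3,4-dihydro-2H-pyran-6-yl]prop-2-enoate
Conditions: DMF-DMA (1.5 equiv), toluene, rt → 45 °C
Reagents that add atoms: N,N-dimethylformamide dimethyl acetal COC(OC)N(C)C
Why: Aminomethylenation of an active methylene: the CH2 flanked by the ester and the vinylogous ketone is by far the most acidic site and condenses with the amide acetal with loss of two methanol, while the C3' methylene should stay untouched under these mild, nearly neutral conditions.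

Step 13
Reactants: 13 5-[(2R,3R)-3-(tert-butyldiphenylsilyloxy)butan-2-yl]-2,4-dimethylbenzene-1,3-diol; 21 methyl (E)-3-(dimethylamino)-2-[(2S)-2-methyl-4-oxo-3,4-dihydro-2H-pyran-6-yl]prop-2-enoate
Product: 23 5-[(2R,3R)-3-(tert-butyldiphenylsilyloxy)butan-2-yl]-7-hydroxy-6,8-dimethyl-3-[(2S)-2-methyl-4-oxo-3,4-dihydro-2H-pyran-6-yl]-2H-chromen-2-one, via aryl acrylate 22 (not isolated)
Conditions: glacial AcOH, 21 (1.3 equiv), N2, 85 °C
Reagents that add atoms: none
Why: Acetic acid protonates the enaminoester at its α-carbon to give an iminium ion, which is attacked by C4a of the resorcinol, the only ring carbon bearing hydrogen and the one activated by the ortho C8a hydroxyl and the para C7 hydroxyl; loss of dimethylamine then gives the aryl acrylate 22 and with it the C4–C4a bond. The acrylate double bond can equilibrate by reversible conjugate addition of acetate or amine, so the isomer with aryl and ester cis is drained by lactonisation. Ring B closes by attack of the C8a hydroxyl on the ester carbonyl, a 6-exo-trig acyl substitution that forms O1–C2 and expels methanol. The closest known reaction type is the Pechmann-type condensation of phenols with 2-substituted 3-(dimethylamino)acrylates (formylacetate equivalents) in hot acetic acid. No stereocentre is created: C2' is protected by the weak acid and moderate temperature (a strong acid would open ring C by a retro-oxa-Michael reaction), and the silyl ether keeps the side-chain oxygen from adding to C4. The step needs site selectivity on ring A and chemoselectivity for the enamine carbon over the ring C vinylogous ester, and the substrates secure both: one free ring carbon, one ortho hydroxyl, and an iminium carbon far more electrophilic than C6'.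

Step 14
Reactants: 23 5-[(2R,3R)-3-(tert-butyldiphenylsilyloxy)butan-2-yl]-7-hydroxy-6,8-dimethyl-3-[(2S)-2-methyl-4-oxo-3,4-dihydro-2H-pyran-6-yl]-2H-chromen-2-one
Product: 24 7-hydroxy-5-[(2R,3R)-3-hydroxybutan-2-yl]-6,8-dimethyl-3-[(2S)-2-methyl-4-oxo-3,4-dihydro-2H-pyran-6-yl]-2H-chromen-2-one
Conditions: HF·pyridine, pyridine/THF, 0 °C → rt
Reagents that add atoms: none
Why: Fluoride-driven silyl ether cleavage under buffered, weakly acidic conditions spares the lactone and the vinylogous ester of ring C, exposes C2' to no base, and breaks only the Si–O bond, so the carbinol keeps its R configuration.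

**Compound list**

1 | 2,6-dimethoxytoluene | Cc1c(OC)cccc1OC | starting material
2 | 2-(3,5-dimethoxy-4-methylphenyl)-4,4,5,5-tetramethyl-1,3,2-dioxaborolane | COc1cc(B2OC(C)(C)C(C)(C)O2)cc(OC)c1C | intermediate
3 | 5-bromo-1,3-dimethoxy-2-methylbenzene | COc1cc(Br)cc(OC)c1C | intermediate
4 | (2R,3R)-butane-2,3-diol | C[C@@H](O)[C@@H](C)O | starting material
5 | (2R,3S)-3-bromobutan-2-yl acetate | CC(=O)O[C@H](C)[C@H](C)Br | intermediate
6 | (2R,3R)-2,3-dimethyloxirane | C[C@H]1O[C@@H]1C | intermediate
7 | (3,5-dimethoxy-4-methylphenyl)magnesium bromide | COc1cc([Mg]Br)cc(OC)c1C | intermediate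
8 | (2R,3R)-3-(3,5-dimethoxy-4-methylphenyl)butan-2-ol | COc1cc([C@@H](C)[C@@H](C)O)cc(OC)c1C | intermediate
9 | (2R,3R)-3-(2-bromo-3,5-dimethoxy-4-methylphenyl)butan-2-ol | COc1c(Br)c([C@@H](C)[C@@H](C)O)cc(OC)c1C | intermediate
10 | (2R,3R)-3-(3,5-dimethoxy-2,4-dimethylphenyl)butan-2-ol | COc1c(C)c([C@@H](C)[C@@H](C)O)cc(OC)c1C | intermediate
11 | 5-[(2R,3R)-3-hydroxybutan-2-yl]-2,4-dimethylbenzene-1,3-diol | Cc1c(O)c(C)c(O)cc1[C@@H](C)[C@@H](C)O | intermediate
12 | 3-(tert-butyldiphenylsilyloxy)-5-[(2R,3R)-3-(tert-butyldiphenylsilyloxy)butan-2-yl]-2,6-dimethylphenol | Cc1c(O)c(C)c(O[Si](c2ccccc2)(c3ccccc3)C(C)(C)C)cc1[C@@H](C)[C@@H](C)O[Si](c4ccccc4)(c5ccccc5)C(C)(C)C | intermediate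
13 | 5-[(2R,3R)-3-(tert-butyldiphenylsilyloxy)butan-2-yl]-2,4-dimethylbenzene-1,3-diol | Cc1c(O)c(C)c(O)cc1[C@@H](C)[C@@H](C)O[Si](c2ccccc2)(c3ccccc3)C(C)(C)C | intermediate
14 | methyl (S)-3-hydroxybutanoate | COC(=O)C[C@H](C)O | starting material
15 | methyl (S)-3-(tert-butyldimethylsilyloxy)butanoate | COC(=O)C[C@H](C)O[Si](C)(C)C(C)(C)C | intermediate
16 | methyl acetoacetate | COC(=O)CC(C)=O | starting material
17 | sodium lithium dianion of methyl acetoacetate | [Na+].[Li+].COC(=O)[CH-]C(=O)[CH2-] | intermediate
18 | methyl (S)-7-(tert-butyldimethylsilyloxy)-3,5-dioxooctanoate | COC(=O)CC(=O)CC(=O)C[C@H](C)O[Si](C)(C)C(C)(C)C | intermediate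
19 | methyl (S)-7-hydroxy-3,5-dioxooctanoate | COC(=O)CC(=O)CC(=O)C[C@H](C)O | intermediate
20 | methyl 2-[(2S)-2-methyl-4-oxo-3,4-dihydro-2H-pyran-6-yl]acetate | COC(=O)CC1=CC(=O)C[C@H](C)O1 | intermediate
21 | methyl (E)-3-(dimethylamino)-2-[(2S)-2-methyl-4-oxo-3,4-dihydro-2H-pyran-6-yl]prop-2-enoate | CN(C)/C=C(/C(=O)OC)C1=CC(=O)C[C@H](C)O1 | intermediate
22 | methyl (Z)-3-{6-[(2R,3R)-3-(tert-butyldiphenylsilyloxy)butan-2-yl]-2,4-dihydroxy-3,5-dimethylphenyl}-2-[(2S)-2-methyl-4-oxo-3,4-dihydro-2H-pyran-6-yl]prop-2-enoate | COC(=O)/C(=C\c1c(O)c(C)c(O)c(C)c1[C@@H](C)[C@@H](C)O[Si](c2ccccc2)(c3ccccc3)C(C)(C)C)C4=CC(=O)C[C@H](C)O4 | intermediate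
23 | 5-[(2R,3R)-3-(tert-butyldiphenylsilyloxy)butan-2-yl]-7-hydroxy-6,8-dimethyl-3-[(2S)-2-methyl-4-oxo-3,4-dihydro-2H-pyran-6-yl]-2H-chromen-2-one | Cc1c(O)c(C)c2oc(=O)c(C3=CC(=O)C[C@H](C)O3)cc2c1[C@@H](C)[C@@H](C)O[Si](c4ccccc4)(c5ccccc5)C(C)(C)C | intermediate
24 | 7-hydroxy-5-[(2R,3R)-3-hydroxybutan-2-yl]-6,8-dimethyl-3-[(2S)-2-methyl-4-oxo-3,4-dihydro-2H-pyran-6-yl]-2H-chromen-2-one | Cc1c(O)c(C)c2oc(=O)c(C3=CC(=O)C[C@H](C)O3)cc2c1[C@@H](C)[C@@H](C)O | target

**Step count and risks**

Total step count: 14. Longest linear sequence: 9 steps (4 → 5 → 6 → 8 → 9 → 10 → 11 → 13 → 23 → 24).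

Steps most likely to fail:

First, step 13. Attack at C4a may be slowed by the neighbouring silyloxybutyl group, so that acidolysis of the enamine, opening and re-closure of ring C (erosion at C2') or loss of the silyl ether could outrun the annulation. The fallback replaces the one-step union by formylation and Knoevenagel condensation. It sets out from 13, which is ortho-formylated at its only free ring carbon with the smallest available carbon electrophile (MgCl2, Et3N, paraformaldehyde, MeCN, reflux) to give 6-[(2R,3R)-3-(tert-butyldiphenylsilyloxy)butan-2-yl]-2,4-dihydroxy-3,5-dimethylbenzaldehyde F1. Knoevenagel condensation of this salicylaldehyde with the active methylene ester 20 (piperidinium acetate cat., EtOH, 50 °C), followed by spontaneous lactonisation, comes back to the route at 23.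

Second, step 8. Chemoselectivity may be poor: the hindered secondary alcohol could silylate incompletely beside the faster phenol, or the alkyl silyl ether could be partly lost during the basic methanolysis. The fallback sets out from 11 and masks the phenols first: BnBr, K2CO3, acetone, reflux should benzylate only the two phenols and give (2R,3R)-3-[3,5-bis(benzyloxy)-2,4-dimethylphenyl]butan-2-ol F2. Silylation of the now unique hydroxyl (TBDPSCl, imidazole, DMF, 40 °C) gives {(2R,3R)-3-[3,5-bis(benzyloxy)-2,4-dimethylphenyl]butan-2-yl}oxy-tert-butyldiphenylsilane F3, and hydrogenolysis (H2, Pd/C, EtOAc, rt) comes back to the route at 13.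

Third, step 10. The dianion may act as a base toward ester 15 (enolisation, then β-elimination of silanolate) in place of acylation. The fallback builds the same carbon chain by aldol addition and oxidation. It sets out from 15, which is reduced (DIBAL-H, CH2Cl2, −78 °C) to (S)-3-(tert-butyldimethylsilyloxy)butanal F4. Addition of dianion 17 to this aldehyde (THF, −78 °C) gives methyl (7S)-7-(tert-butyldimethylsilyloxy)-5-hydroxy-3-oxooctanoate F5 as a mixture of C5 epimers, which is of no consequence. Oxidation of the C5 alcohol with Dess–Martin periodinane (CH2Cl2, rt) comes back to the route at 18.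

**Further compounds**

F1 | step 13 | 6-[(2R,3R)-3-(tert-butyldiphenylsilyloxy)butan-2-yl]-2,4-dihydroxy-3,5-dimethylbenzaldehyde | Cc1c(O)c(C)c(O)c(C=O)c1[C@@H](C)[C@@H](C)O[Si](c2ccccc2)(c3ccccc3)C(C)(C)C
F2 | step 8 | (2R,3R)-3-[3,5-bis(benzyloxy)-2,4-dimethylphenyl]butan-2-ol | Cc1c(OCc2ccccc2)c(C)c(OCc3ccccc3)cc1[C@@H](C)[C@@H](C)O
F3 | step 8 | {(2R,3R)-3-[3,5-bis(benzyloxy)-2,4-dimethylphenyl]butan-2-yl}oxy-tert-butyldiphenylsilane | Cc1c(OCc2ccccc2)c(C)c(OCc3ccccc3)cc1[C@@H](C)[C@@H](C)O[Si](c4ccccc4)(c5ccccc5)C(C)(C)C
F4 | step 10 | (S)-3-(tert-butyldimethylsilyloxy)butanal | O=CC[C@H](C)O[Si](C)(C)C(C)(C)C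
F5 | step 10 | methyl (7S)-7-(tert-butyldimethylsilyloxy)-5-hydroxy-3-oxooctanoate (both C5 epimers) | COC(=O)CC(=O)CC(O)C[C@H](C)O[Si](C)(C)C(C)(C)C
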